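**Plan**

- Retrosynthesis: the C3 carbinol is traced back to a ketone and the Ca=Cb enol ether to a lactol. The pyran ring O1–C2–C3–C4–Cb–Ca (Ca on ring B and O1, Cb on the prenylated ring A, both shared with the oxepine) is then the oxidative ring-expansion (Achmatowicz) image of a flat 2,3-diaryl furan carrying the tertiary carbinol C2 on its free α-carbon, so the O1–Ca bond is cut there.
- The furyl carbinol is cut at C2–CH3 (methyl addition to a furyl ketone), at the furan–C2 bond (acylation of the lithiated furan) and at the furan (two-carbon annulation of a dibenzo[b,f]oxepin-10-one). The oxepinone is cut at the diaryl ether C–O bond (SNAr) and at the Cb–ring A bond (ketone α-arylation).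
- Forward: ring A bromide + ring B acetophenone → deoxybenzoin → seven-membered oxepine ring → furan ring → side chain and C2 → pyranone ring by furan dearomatisation → enol ether, C3 alcohol, free phenols.
- Stereochemistry: C2 (S) from a ligand-controlled enantioselective Me2Zn addition; C3 (S) from a Corey–Bakshi–Shibata reduction next to the quaternary C2; every other center formed on the way is transient.

Key step: step 13

Remarks: pyran numbering is O1, C2, C3, C4; Ca and Cb are the two alkene carbons shared by pyran and oxepine; ring A is the prenylated ring; TIPS = triisopropylsilyl, THP = tetrahydropyran-2-yl. Assumption: the titanium bis(sulfonamide) diol catalyst of step 12 is taken to tell the furyl from the alkyl side of ketone 19 as it tells aryl from alkyl in aryl alkyl ketones, and the ligand antipode that places methyl on the Re face is the one used.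

**Step 1**
Reactants: 1 4,6-dibromoresorcinol
Product: 2 1,5-dibromo-2,4-bis(triisopropylsilyloxy)benzene
Conditions: TIPSCl (2.4 equiv), imidazole, DMAP (cat.), DMF, 40 °C
Reagents that add atoms: triisopropylsilyl chloride, CC(C)[Si](Cl)(C(C)C)C(C)C
Why: Routine silylation of both phenols; the bulky TIPS group is chosen because it should resist the 1,3 O-to-C silyl shift of the ortho-lithiated aryl ether formed in step 2.

**Step 2**
Reactants: 2 1,5-dibromo-2,4-bis(triisopropylsilyloxy)benzene; 3 prenyl bromide (1-bromo-3-methylbut-2-ene)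
Product: 5 1-bromo-5-(3-methylbut-2-enyl)-2,4-bis(triisopropylsilyloxy)benzene, via aryllithium 4 (not isolated)
Conditions: n-BuLi (1.05 equiv), THF, −78 °C; CuBr·SMe2 (10 mol %), then 3, −78 → −20 °C
Reagents that add atoms: none
Why: Single bromine–lithium exchange on a symmetric dibromide (the first carbanion disfavours a second exchange) followed by copper-catalysed SN2 allylation at the primary carbon of prenyl bromide; because the two bromides of 2 are equivalent, no regiochemical question arises.

**Step 3**
Reactants: 6 2'-fluoro-4'-hydroxyacetophenone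
Product: 7 1-[2-fluoro-4-(tetrahydro-2H-pyran-2-yloxy)phenyl]ethanone (racemic acetal)
Conditions: 3,4-dihydro-2H-pyran, PPTS (cat.), CH2Cl2, 25 °C
Reagents that add atoms: 3,4-dihydro-2H-pyran, C1=COCCC1
Why: Acid-catalysed acetalisation of the phenol; the THP ether is stable to base, fluoride and palladium, so the ring B oxygen cannot become a phenoxide that would switch off the later SNAr, and it is removable under very mild acid.

**Step 4**
Reactants: 5 1-bromo-5-(3-methylbut-2-enyl)-2,4-bis(triisopropylsilyloxy)benzene; 7 1-[2-fluoro-4-(tetrahydro-2H-pyran-2-yloxy)phenyl]ethanone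
Product: 8 2-[5-(3-methylbut-2-enyl)-2,4-bis(triisopropylsilyloxy)phenyl]-1-[2-fluoro-4-(tetrahydro-2H-pyran-2-yloxy)phenyl]ethanone
Conditions: Pd(OAc)2 (3 mol %), XPhos (6 mol %), K3PO4, toluene, 90 °C
Reagents that add atoms: none
Why: Palladium-catalysed ketone α-arylation (Buchwald–Hartwig type) of the methyl ketone enolate with the aryl bromide after oxidative addition to zerovalent palladium; the ortho-silyloxy group of 5 should discourage a second arylation, and K3PO4 in toluene should leave silyl ethers, THP acetal and C–F bond untouched.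

**Step 5**
Reactants: 8 the deoxybenzoin of step 4
Product: 10 3-hydroxy-2-(3-methylbut-2-enyl)-7-(tetrahydro-2H-pyran-2-yloxy)dibenzo[b,f]oxepin-10(11H)-one, via dicesium diphenoxide 9 (not isolated)
Conditions: CsF (4 equiv), DMF (0.02 M), 25 → 85 °C, argon; aqueous NH4Cl work-up
Reagents that add atoms: none
Why: Fluoride cleaves both aryl silyl ethers and the phenoxide ortho to the benzylic methylene displaces the fluoride activated by the ortho carbonyl (intramolecular SNAr through a Meisenheimer adduct, seven-membered ring); the other phenoxide cannot reach the C–F carbon, the THP ether keeps ring B from becoming a deactivating phenoxide, and dilution suppresses intermolecular etherification.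

**Step 6**
Reactants: 10 the THP-protected hydroxy oxepinone
Product: 11 3,7-dihydroxy-2-(3-methylbut-2-enyl)dibenzo[b,f]oxepin-10(11H)-one
Conditions: PPTS (0.2 equiv), MeOH, 40 °C
Reagents that add atoms: none
Why: Transacetalisation of the very labile aryl THP ether to methanol under buffered acid, mild enough that the ortho-prenyl phenol should not cyclise to a chroman.

**Step 7**
Reactants: 11 3,7-dihydroxy-2-(3-methylbut-2-enyl)dibenzo[b,f]oxepin-10(11H)-one
Product: 12 2-(3-methylbut-2-enyl)-3,7-bis(triisopropylsilyloxy)dibenzo[b,f]oxepin-10(11H)-one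
Conditions: TIPSCl (2.5 equiv), imidazole, DMF, 25 °C
Reagents that add atoms: triisopropylsilyl chloride, CC(C)[Si](Cl)(C(C)C)C(C)C
Why: Standard silylation of both phenols, giving the base-stable, fluoride-labile protection carried to the end.

**Step 8**
Reactants: 12 bis(TIPS) oxepinone; 13 bromoacetaldehyde diethyl acetal (2-bromo-1,1-diethoxyethane)
Product: 14 11-(2,2-diethoxyethyl)-2-(3-methylbut-2-enyl)-3,7-bis(triisopropylsilyloxy)dibenzo[b,f]oxepin-10(11H)-one (racemic)
Conditions: KN(SiMe3)2 (1.1 equiv), THF–DMPU, 0 °C; 13 (1.5 equiv), Bu4NI (0.2 equiv), 0 → 50 °C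
Reagents that add atoms: none
Why: C-Alkylation of the doubly benzylic potassium enolate of the cyclic deoxybenzoin at Cb, helped by in situ Finkelstein exchange and a dipolar cosolvent; the racemic center at Cb disappears in the next step.

**Step 9**
Reactants: 14 the keto acetal of step 8
Product: 15 2,3-diaryl furan fused across Ca–Cb of the dibenzo[b,f]oxepine (furan O on Ca; free α-CH and β-CH; ring A prenyl and OTIPS; ring B OTIPS)
Conditions: p-TsOH·H2O (10 mol %), toluene, 50 °C
Reagents that add atoms: none
Why: Paal–Knorr-type cyclodehydration in which acid unmasks the aldehyde as an oxocarbenium ion, the enol oxygen of the Ca ketone adds and two molecules of ethanol are lost, driven by aromatisation.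

**Step 10**
Reactants: 16 5-methylhex-4-enoic acid
Product: 17 N-methoxy-N,5-dimethylhex-4-enamide
Conditions: 1,1'-carbonyldiimidazole, CH2Cl2, 25 °C; then MeNH(OMe)·HCl
Reagents that add atoms: N,O-dimethylhydroxylamine hydrochloride, CNOC.Cl
Why: Amide formation through the acyl imidazole, a standard preparation of a Weinreb amide that leaves the trisubstituted alkene alone.

**Step 11**
Reactants: 15 furan-fused bis(TIPS) dibenzoxepine; 17 N-methoxy-N,5-dimethylhex-4-enamide
Product: 19 furyl ketone (5-methylhex-4-enoyl group on the furan α-carbon of 15), via 2-lithiofuran 18 (not isolated)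
Conditions: n-BuLi (1.1 equiv), THF, −78 → −20 °C; then 17, −78 → 0 °C
Reagents that add atoms: none
Why: Oxygen-directed deprotonation of the only furan α-C–H, the most acidic C–H of 15, and Weinreb ketone synthesis, whose chelated tetrahedral adduct should prevent over-addition.

**Step 12**
Reactants: 19 furyl ketone
Product: 20 (S)-tertiary furyl carbinol: (2S)-6-methyl-2-(furyl)hept-5-en-2-ol on the furan α-carbon of the bis(TIPS) furo-dibenzoxepine
Conditions: Me2Zn (3 equiv), Ti(OiPr)4 (1.2 equiv), trans-cyclohexane-1,2-diamine bis(2-exo-hydroxy-10-camphorsulfonamide) ligand (10 mol %, antipode adding to the Re face), toluene–hexane, 25 °C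
Reagents that add atoms: dimethylzinc, C[Zn]C
Why: Titanium-promoted enantioselective dialkylzinc addition to an aryl alkyl ketone under bis(sulfonamide) diol control; the chiral titanium complex should distinguish the flat furyl group from the primary alkyl chain and deliver methyl to the Re face (O > furyl > CH2), which sets C2 as S.

**Step 13**
Reactants: 20 (S)-tertiary furyl carbinol
Product: 23 6-hydroxy-2H-pyran-3(6H)-one fused to the oxepine (C2 S; lactol carbon Ca as both anomers), via furan endoperoxide 21 (not isolated), via cis-enedione 22 (not isolated)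
Conditions: O2, tetraphenylporphyrin (1 mol %), visible light, CH2Cl2, −78 °C, until 20 is consumed; then Me2S (5 equiv), −78 → 25 °C
Reagents that add atoms: dioxygen (as singlet oxygen), O=O
Why: Singlet oxygen from the photoexcited porphyrin adds [4+2] across the two α-carbons of the electron-rich trisubstituted 2,3-diaryl furan to give endoperoxide 21; Me2S removes one peroxide oxygen and the bicycle collapses to the cis-enedione 22, whose Z geometry is inherited from the furan. The C2 hydroxyl then adds to the ring B aryl ketone Ca in a 6-exo-trig hemiketalisation, forming the O1–Ca bond and the pyranone ring with its carbonyl at C3. The closest known reaction type is the photooxygenation variant of the Achmatowicz rearrangement of furyl carbinols. No lasting stereocenter is created: the lactol carbon forms as both anomers and is made planar again in step 15, while C2 bears no hydrogen and has none of its bonds broken, so its configuration from step 12 is carried through. The selectivity needed is furan cycloaddition over ene reaction at the two trisubstituted alkenes; it rests on the much higher singlet-oxygen reactivity of the diaryl furan, reinforced by −78 °C and by stopping at consumption of 20.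

**Step 14**
Reactants: 23 hydroxy pyranone
Product: 24 6-hydroxytetrahydropyran-3-one fused to the oxepinone skeleton (C2 S; Ca–OH and Cb–H as diastereomer mixture)
Conditions: [(Ph3P)CuH]6 (0.4 equiv), H2O (3 equiv), degassed toluene, 25 °C
Reagents that add atoms: none
Why: Conjugate hydride transfer from the phosphine-stabilised copper hydride to the enone (or to its open ene-dione tautomer, which gives the same product) and protonation of the copper enolate by water; the reagent should spare isolated trisubstituted alkenes, aryl silyl ethers and saturated ketones, and the new center at Cb is of no consequence.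

**Step 15**
Reactants: 24 saturated lactol ketone
Product: 26 2H-pyran-3(4H)-one with the Ca=Cb enol ether shared with the dibenzo[b,f]oxepine (C2 S), via lactol mesylate 25 (not isolated)
Conditions: MsCl (3 equiv), Et3N (8 equiv), CH2Cl2, 0 → 25 °C
Reagents that add atoms: none
Why: Lactol-to-enol-ether dehydration in which the mesylate ionises to an oxocarbenium ion stabilised by O1 and the para-silyloxy ring B, and triethylamine removes the only adjacent proton (the benzylic Cb–H) to give the tetrasubstituted alkene conjugated with both arenes; basic conditions are chosen to avoid acid-catalysed return of the 1,4-dicarbonyl tautomer to the furan.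

**Step 16**
Reactants: 26 enol ether ketone
Product: 27 (2S,3S)-alcohol, bis(TIPS) ether of the target (C3–OH cis to the 4-methylpent-3-enyl chain)
Conditions: (R)-2-methyl-CBS-oxazaborolidine (0.5 equiv), catecholborane (2 equiv), toluene, −60 → −30 °C
Reagents that add atoms: none
Why: Corey–Bakshi–Shibata reduction in which the ketone binds the oxazaborolidine boron anti to its larger flank (quaternary C2 versus the C4 methylene) and hydride enters the face giving 3S, the (R)-catalyst being the antipode of the one that turns acetophenone into the (R)-alcohol; catecholborane at low temperature should not hydroborate the trisubstituted alkenes.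

**Step 17**
Reactants: 27 (2S,3S)-bis(TIPS) ether
Product: 28 CNP0185870.1, the (2S,3S)-diphenol
Conditions: Bu4NF (2.4 equiv), AcOH (2.4 equiv), THF, 0 °C
Reagents that add atoms: none
Why: Fluoride cleavage of both aryl silyl ethers, buffered with acetic acid so that the enol ether and the electron-rich diphenol are not exposed to strongly basic phenoxide conditions.

**Compound list**

1 | 4,6-dibromoresorcinol | Oc1cc(O)c(Br)cc1Br | starting material
2 | 1,5-dibromo-2,4-bis(triisopropylsilyloxy)benzene | CC(C)[Si](Oc1cc(O[Si](C(C)C)(C(C)C)C(C)C)c(Br)cc1Br)(C(C)C)C(C)C | intermediate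
3 | prenyl bromide (1-bromo-3-methylbut-2-ene) | CC(C)=CCBr | starting material
4 | 5-bromo-2,4-bis(triisopropylsilyloxy)phenyllithium | [Li]c1cc(Br)c(O[Si](C(C)C)(C(C)C)C(C)C)cc1O[Si](C(C)C)(C(C)C)C(C)C | intermediate
5 | 1-bromo-5-(3-methylbut-2-enyl)-2,4-bis(triisopropylsilyloxy)benzene | CC(C)=CCc1cc(Br)c(O[Si](C(C)C)(C(C)C)C(C)C)cc1O[Si](C(C)C)(C(C)C)C(C)C | intermediate
6 | 2'-fluoro-4'-hydroxyacetophenone | CC(=O)c1ccc(O)cc1F | starting material
7 | 1-[2-fluoro-4-(tetrahydro-2H-pyran-2-yloxy)phenyl]ethanone (racemic acetal) | CC(=O)c1ccc(OC2CCCCO2)cc1F | intermediate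
8 | 2-[5-(3-methylbut-2-enyl)-2,4-bis(triisopropylsilyloxy)phenyl]-1-[2-fluoro-4-(tetrahydro-2H-pyran-2-yloxy)phenyl]ethanone | O=C(Cc1cc(CC=C(C)C)c(O[Si](C(C)C)(C(C)C)C(C)C)cc1O[Si](C(C)C)(C(C)C)C(C)C)c1ccc(OC2CCCCO2)cc1F | intermediate
9 | 2-[2,4-dihydroxy-5-(3-methylbut-2-enyl)phenyl]-1-[2-fluoro-4-(tetrahydro-2H-pyran-2-yloxy)phenyl]ethanone, present in the flask as its dicesium diphenoxide | O=C(Cc1cc(CC=C(C)C)c(O)cc1O)c1ccc(OC2CCCCO2)cc1F | intermediate
10 | 3-hydroxy-2-(3-methylbut-2-enyl)-7-(tetrahydro-2H-pyran-2-yloxy)dibenzo[b,f]oxepin-10(11H)-one | O=C1Cc2cc(CC=C(C)C)c(O)cc2Oc2cc(OC3CCCCO3)ccc21 | intermediate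
11 | 3,7-dihydroxy-2-(3-methylbut-2-enyl)dibenzo[b,f]oxepin-10(11H)-one | O=C1Cc2cc(CC=C(C)C)c(O)cc2Oc2cc(O)ccc21 | intermediate
12 | 2-(3-methylbut-2-enyl)-3,7-bis(triisopropylsilyloxy)dibenzo[b,f]oxepin-10(11H)-one | O=C1Cc2cc(CC=C(C)C)c(O[Si](C(C)C)(C(C)C)C(C)C)cc2Oc2cc(O[Si](C(C)C)(C(C)C)C(C)C)ccc21 | intermediate
13 | bromoacetaldehyde diethyl acetal | CCOC(CBr)OCC | starting material
14 | 11-(2,2-diethoxyethyl)-2-(3-methylbut-2-enyl)-3,7-bis(triisopropylsilyloxy)dibenzo[b,f]oxepin-10(11H)-one (racemic) | CCOC(CC1C(=O)c2ccc(O[Si](C(C)C)(C(C)C)C(C)C)cc2Oc2cc(O[Si](C(C)C)(C(C)C)C(C)C)c(CC=C(C)C)cc21)OCC | intermediate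
15 | furan fused across Ca–Cb of the dibenzo[b,f]oxepine, furan O on Ca, free α-CH; ring A prenyl and OTIPS, ring B OTIPS | c1cc2c(o1)-c1ccc(O[Si](C(C)C)(C(C)C)C(C)C)cc1Oc1cc(O[Si](C(C)C)(C(C)C)C(C)C)c(CC=C(C)C)cc1-2 | intermediate
16 | 5-methylhex-4-enoic acid | CC(C)=CCCC(=O)O | starting material
17 | N-methoxy-N,5-dimethylhex-4-enamide | CC(C)=CCCC(=O)N(C)OC | intermediate
18 | α-lithio derivative of furan 15 | [Li]c1cc2c(o1)-c1ccc(O[Si](C(C)C)(C(C)C)C(C)C)cc1Oc1cc(O[Si](C(C)C)(C(C)C)C(C)C)c(CC=C(C)C)cc1-2 | intermediate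
19 | furyl ketone: 5-methylhex-4-enoyl group on the furan α-carbon of 15 | CC(C)=CCCC(=O)c1cc2c(o1)-c1ccc(O[Si](C(C)C)(C(C)C)C(C)C)cc1Oc1cc(O[Si](C(C)C)(C(C)C)C(C)C)c(CC=C(C)C)cc1-2 | intermediate
20 | (S)-tertiary furyl carbinol (methyl, hydroxyl and 4-methylpent-3-enyl on the carbinol carbon) | CC(C)=CCC[C@](C)(O)c1cc2c(o1)-c1ccc(O[Si](C(C)C)(C(C)C)C(C)C)cc1Oc1cc(O[Si](C(C)C)(C(C)C)C(C)C)c(CC=C(C)C)cc1-2 | intermediate
21 | furan endoperoxide of 20 (peroxide bridge between the two furan α-carbons, bridgehead diastereomers) | CC(C)=CCC[C@](C)(O)C12OOC3(O1)C(=C2)c1cc(CC=C(C)C)c(O[Si](C(C)C)(C(C)C)C(C)C)cc1Oc1cc(O[Si](C(C)C)(C(C)C)C(C)C)ccc13 | intermediate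
22 | (Z)-enedione: 11-ylidene dibenzo[b,f]oxepin-10-one whose exocyclic CH carries the (S)-α-hydroxy ketone side chain | CC(C)=CCC[C@](C)(O)C(=O)/C=C1\C(=O)c2ccc(O[Si](C(C)C)(C(C)C)C(C)C)cc2Oc2cc(O[Si](C(C)C)(C(C)C)C(C)C)c(CC=C(C)C)cc21 | intermediate
23 | 6-hydroxy-2H-pyran-3(6H)-one fused to the oxepine, C2 S, both lactol anomers | CC(C)=CCC[C@]1(C)OC2(O)C(=CC1=O)c1cc(CC=C(C)C)c(O[Si](C(C)C)(C(C)C)C(C)C)cc1Oc1cc(O[Si](C(C)C)(C(C)C)C(C)C)ccc12 | intermediate
24 | 6-hydroxytetrahydropyran-3-one (Cb–H, Ca–OH; diastereomer mixture), C2 S | CC(C)=CCC[C@]1(C)OC2(O)C(CC1=O)c1cc(CC=C(C)C)c(O[Si](C(C)C)(C(C)C)C(C)C)cc1Oc1cc(O[Si](C(C)C)(C(C)C)C(C)C)ccc12 | intermediate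
25 | methanesulfonate of lactol 24 | CC(C)=CCC[C@]1(C)OC2(OS(C)(=O)=O)C(CC1=O)c1cc(CC=C(C)C)c(O[Si](C(C)C)(C(C)C)C(C)C)cc1Oc1cc(O[Si](C(C)C)(C(C)C)C(C)C)ccc12 | intermediate
26 | 2H-pyran-3(4H)-one with the Ca=Cb enol ether shared with the dibenzo[b,f]oxepine, C2 S | CC(C)=CCC[C@]1(C)OC2=C(CC1=O)c1cc(CC=C(C)C)c(O[Si](C(C)C)(C(C)C)C(C)C)cc1Oc1cc(O[Si](C(C)C)(C(C)C)C(C)C)ccc12 | intermediate
27 | (2S,3S)-alcohol, bis(TIPS) ether of the target | CC(C)=CCC[C@]1(C)OC2=C(C[C@@H]1O)c1cc(CC=C(C)C)c(O[Si](C(C)C)(C(C)C)C(C)C)cc1Oc1cc(O[Si](C(C)C)(C(C)C)C(C)C)ccc12 | intermediate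
28 | CNP0185870.1, (2S,3S) | CC(C)=CCC[C@]1(C)OC2=C(C[C@@H]1O)c1cc(CC=C(C)C)c(O)cc1Oc1cc(O)ccc12 | target

**Step count**

Total: 17 steps. Longest linear sequence: 15 steps (1, 2, 4, 5, 6, 7, 8, 9, 11, 12, 13, 14, 15, 16, 17); steps 3 and 10 are one-step side branches.

**Steps most likely to fail**

Step 12. The methyl transfer may be slow on a hindered, electron-rich 2-acylfuran, and the catalyst may discriminate poorly between the furyl group and the primary alkyl chain, giving low enantiomeric purity at C2. Fallback: setting out from furan 15, the lithiofuran 18 is added to commercial 6-methylhept-5-en-2-one (THF, −78 °C) to give the racemic tertiary alcohol F1 in one step, bypassing ketone 19. The enantiomers are then separated by preparative chromatography on a chiral stationary phase, the (R)-enantiomer F2 being set aside, and the route is rejoined at 20.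

Step 15. The reduced compound may sit largely as the open 1,4-diketone, which can close back to the furan (Paal–Knorr) or fail to be activated at the tertiary lactol oxygen, so the dehydration may stall or revert. Fallback: setting out from hydroxy pyranone 23 (steps 14 and 15 are both replaced), the lactol is deoxygenated ionically with Et3SiH and BF3·OEt2 in CH2Cl2 at −78 °C to the 6H-pyran-3-one F3, which carries hydrogen on Ca. DBU in CH2Cl2 then moves the alkene out of conjugation with the ketone into the Ca=Cb position by γ-deprotonation and α-protonation, rejoining the route at 26.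

Step 8. SN2 displacement at the β,β-dialkoxyethyl bromide is slow, so heating may bring O-alkylation or loss of silyl groups before C-alkylation is complete. Fallback: setting out from oxepinone 12, the enolate is alkylated with the far more reactive 1-bromo-3,3-dimethoxypropan-2-one to give the 1,4-diketone acetal F4. p-TsOH in wet toluene closes the furan and unmasks the aldehyde, giving the furan-2-carbaldehyde F5; 4-methylpent-3-enylmagnesium bromide adds to give the secondary furyl carbinol F6; MnO2 oxidises it to ketone 19, where the route is rejoined (steps 9, 10 and 11 are not needed).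

**Further compounds**

F1 | step 12 | racemic tertiary furyl carbinol (racemate of 20) | CC(C)=CCCC(C)(O)c1cc2c(o1)-c1ccc(O[Si](C(C)C)(C(C)C)C(C)C)cc1Oc1cc(O[Si](C(C)C)(C(C)C)C(C)C)c(CC=C(C)C)cc1-2
F2 | step 12 | (R)-enantiomer of 20 | CC(C)=CCC[C@@](C)(O)c1cc2c(o1)-c1ccc(O[Si](C(C)C)(C(C)C)C(C)C)cc1Oc1cc(O[Si](C(C)C)(C(C)C)C(C)C)c(CC=C(C)C)cc1-2
F3 | step 15 | 6H-pyran-3-one with hydrogen on Ca (C2 S, Ca epimers) | CC(C)=CCC[C@]1(C)OC2C(=CC1=O)c1cc(CC=C(C)C)c(O[Si](C(C)C)(C(C)C)C(C)C)cc1Oc1cc(O[Si](C(C)C)(C(C)C)C(C)C)ccc12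
F4 | step 8 | 11-(3,3-dimethoxy-2-oxopropyl)-2-(3-methylbut-2-enyl)-3,7-bis(triisopropylsilyloxy)dibenzo[b,f]oxepin-10(11H)-one (racemic) | COC(OC)C(=O)CC1C(=O)c2ccc(O[Si](C(C)C)(C(C)C)C(C)C)cc2Oc2cc(O[Si](C(C)C)(C(C)C)C(C)C)c(CC=C(C)C)cc21
F5 | step 8 | furan-2-carbaldehyde: formyl group on the furan α-carbon of 15 | O=Cc1cc2c(o1)-c1ccc(O[Si](C(C)C)(C(C)C)C(C)C)cc1Oc1cc(O[Si](C(C)C)(C(C)C)C(C)C)c(CC=C(C)C)cc1-2
F6 | step 8 | secondary furyl carbinol: 1-hydroxy-5-methylhex-4-enyl group on the furan α-carbon of 15 (racemic) | CC(C)=CCCC(O)c1cc2c(o1)-c1ccc(O[Si](C(C)C)(C(C)C)C(C)C)cc1Oc1cc(O[Si](C(C)C)(C(C)C)C(C)C)c(CC=C(C)C)cc1-2
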